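**Retrosynthetic overview**

1. The target is a 1,4-epoxygermacranolide. It has a ten-membered carbocycle (C1–C10), a tetrahydrofuran ring closed by the C1–O–C4 hemiketal oxygen, and a γ-ylidene butenolide fused at C6/C7 (O–C6, C7=C11, C12=O).
2. Last disconnection: the hemiketal opens to a C1 ketone and a C4 tertiary alcohol (carried as a PMB ether); the C10 and C13 acetates are put on just before.
3. Key disconnection: the C3–C4 bond. The C1 carbonyl carbon and the C5=C6 enol-lactone double bond flank C2–C3–C4 in the ten-membered ring (a cyclodec-5-enone whose alkene carbon C6 bears oxygen). This is the retron of an anionic oxy-Cope ring expansion of a 1-vinyl-2-alkenylcyclohexane-1,2-diol; a C7 ketone next to C6 lets the C6 enolate be acylated and closed to the butenolide by intramolecular Horner–Wadsworth–Emmons reaction in the same flask.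
4. The cyclohexanone precursor comes from (−)-quinic acid. C8 is bought; C10, C6 and C1 are set by additions to ketones from the face opposite the ring oxygens; C4 and the C5=C6 geometry follow by chair chirality transfer; C1 is fixed on hemiketal closure.
5. Ring order: cyclohexane (chiral pool) → ten-membered carbocycle and butenolide (key step) → tetrahydrofuran hemiketal (last step).

Key step: step 20

Remark: germacrane numbering is used from compound 8 on (C1 hemiketal carbon, C4 ether carbon with C15H3, C10 acetoxy carbon with C14H3, C12 lactone carbonyl, C13 acetoxymethyl), β is the face of the C8 oxygen, and 1-(trimethylsilyl)propyne, (triisopropylsiloxy)methyl chloride and benzyl diethylphosphonoacetate are taken as commercial.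

**Route**

Step 1
Reactants: 1 (−)-quinic acid
Product: 2 quinide (quinic acid 1,5-lactone; C3–OH equatorial, C4–OH axial, C1–OH tertiary)
Conditions: TsOH·H2O (cat.), toluene/DMF, reflux, Dean–Stark
Reagents that add atoms: none
Why: Acid-catalysed lactonisation (Fischer esterification) of the carboxyl group onto the cis C5 hydroxyl after ring flip; no stereocentre is touched.

Step 2
Reactants: 2 quinide
Product: 3 3-O-(4-methoxybenzyl)quinide
Conditions: Bu2SnO, toluene, reflux (−H2O); then PMBCl, CsF, DMF, rt
Reagents that add atoms: 4-methoxybenzyl chloride, COc1ccc(CCl)cc1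
Why: Stannylene-acetal-mediated regioselective O-alkylation of the cis-3,4-diol at its equatorial (C3) oxygen; the tertiary C1 hydroxyl is not engaged.

Step 3
Reactants: 3 3-O-(4-methoxybenzyl)quinide
Product: 4 3-O-(4-methoxybenzyl)-4-O-(triisopropylsilyl)quinide
Conditions: TIPSOTf, 2,6-lutidine, CH2Cl2, −78 to 0 °C
Reagents that add atoms: triisopropylsilyl triflate, CC(C)[Si](C(C)C)(C(C)C)OS(=O)(=O)C(F)(F)F
Why: Silylation (silyl triflate/hindered base) of the one remaining secondary hydroxyl; the tertiary C1–OH is too hindered for TIPS, and TIPS is chosen because it should not migrate to the neighbouring alkoxide in step 4.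

Step 4
Reactants: 4 3-O-(4-methoxybenzyl)-4-O-(triisopropylsilyl)quinide
Product: 5 1-(hydroxymethyl)-3-(PMB-oxy)-4-(TIPS-oxy)cyclohexane-1,5-diol (quinic acid numbering and configuration)
Conditions: NaBH4, EtOH, 0 °C to rt
Reagents that add atoms: none
Why: Hydride reduction of the strained bridged lactone to the primary alcohol, which frees the C5 hydroxyl; no stereocentre is touched.

Step 5
Reactants: 5 triol
Product: 6 5-hydroxy-3-(PMB-oxy)-4-(TIPS-oxy)cyclohexan-1-one (3-O/4-O cis, 5-OH trans to them)
Conditions: NaIO4, THF/pH 7 buffer, 0 °C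
Reagents that add atoms: none
Why: Malaprade glycol cleavage of the only free 1,2-diol (tertiary OH/CH2OH) gives the cyclohexanone.

Step 6
Reactants: 6 β-hydroxy ketone
Product: 8 (4S,5R)-5-(PMB-oxy)-4-(TIPS-oxy)cyclohex-2-en-1-one (C10 ketone and C1=C6 alkene with 7β-OTIPS and 8β-OPMB), via mesylate 7 (not isolated)
Conditions: MsCl, Et3N, CH2Cl2, 0 °C to rt
Reagents that add atoms: none
Why: Mesylation followed in the same flask by E1cB elimination gives the conjugated enone, the mesylate leaving far faster than the ether oxygen on the other side of the ketone.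

Step 7
Reactants: 8 enone
Product: 9 tertiary allylic alcohol (10β-OH and 10α-CH3 with 7β-OTIPS and 8β-OPMB; C1=C6 alkene)
Conditions: MeLi, Et2O, −78 °C
Reagents that add atoms: methyllithium, C[Li]
Why: 1,2-Addition of an organolithium to the enone carbonyl from the α face, anti to the C7 and C8 oxygen substituents, sets C10 with its hydroxyl β (cis to O8).

Step 8
Reactants: 9 tertiary allylic alcohol
Product: 10 triol (1α,6α-diol added to 9)
Conditions: OsO4 (cat.), NMO, acetone/H2O, rt
Reagents that add atoms: N-methylmorpholine N-oxide, C[N+]1([O-])CCOCC1, and water, O (both oxygens delivered through OsO4, O=[Os](=O)(=O)=O)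
Why: Upjohn syn-dihydroxylation from the α face, anti to the β allylic oxygen substituents at C10 and C7; both new carbinol centres are transient because each later becomes a ketone.

Step 9
Reactants: 10 triol
Product: 11 acyloin (C6 ketone and 1α-OH)
Conditions: TEMPO (cat.), PhI(OAc)2, CH2Cl2, rt
Reagents that add atoms: none
Why: Oxoammonium (TEMPO) oxidation is governed by steric access, and the C1 carbinol is axial and next to the fully substituted C10 while the C6 carbinol is equatorial, so the C6 ketone should form and the resulting α-hydroxy ketone should resist further oxidation.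

Step 10
Reactants: 12 1-(trimethylsilyl)prop-1-yne
Product: 13 1-bromoprop-1-yne (used as a solution)
Conditions: NBS, AgNO3 (cat.), acetone, rt
Reagents that add atoms: N-bromosuccinimide, O=C1CCC(=O)N1Br
Why: Silver-catalysed bromodesilylation of an alkynylsilane.

Step 11
Reactants: 13 1-bromoprop-1-yne; 14 4-methoxybenzyl alcohol
Product: 15 (Z)-1-bromo-2-[(4-methoxybenzyl)oxy]prop-1-ene
Conditions: KOH (cat.), DMSO, rt
Reagents that add atoms: none
Why: Base-mediated nucleophilic anti-hydroalkoxylation of a 1-bromoalkyne, in which the alkoxide adds to the carbon remote from bromine and anti protonation of the α-bromovinyl anion leaves Br and OR cis (Z).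

Step 12
Reactants: 11 acyloin; 15 (Z)-bromo enol ether
Product: 17 C6 adduct (6β-OH and 6α-[(Z)-2-(PMB-oxy)prop-1-enyl] with 1α-OH and 10β-OH), via alkenyllithium 16 (not isolated)
Conditions: 15 (3.5 equiv), t-BuLi (7 equiv), Et2O, −78 °C; then 11, THF, −78 to −40 °C
Reagents that add atoms: none
Why: Bromine–lithium exchange gives the configurationally stable, internally chelated (Z)-β-alkoxyvinyllithium, which adds 1,2 to the C6 ketone from the α face (the β face is screened by the adjacent C7–OTIPS and the C8 and C10 oxygens, and the C1 alkoxide can deliver the reagent), setting C6 with its hydroxyl β.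

Step 13
Reactants: 17 C6 adduct
Product: 18 C1 ketone
Conditions: SO3·pyridine, DMSO, i-Pr2NEt, CH2Cl2, 0 °C
Reagents that add atoms: none
Why: Parikh–Doering oxidation of the only secondary alcohol under non-acidic conditions that the enol ether and the tertiary allylic alcohol tolerate and that do not cleave 1,2-diols.

Step 14
Reactants: 18 C1 ketone
Product: 19 divinyl diol (1β-OH and 1α-vinyl, cis to the C6 alkenyl group)
Conditions: CH2=CHMgBr (5 equiv), THF, −20 to 0 °C
Reagents that add atoms: vinylmagnesium bromide, C=C[Mg]Br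
Why: Grignard 1,2-addition to a non-enolisable ketone by axial attack from the α face of the chair whose two flanking C–O bonds (C10, C6) are axial (polar Felkin–Anh control, the flipped chair suffering a syn-diaxial CH3/alkenyl clash), setting C1 with its hydroxyl β.

Step 15
Reactants: 19 divinyl diol
Product: 20 tetraol (7β-OH free)
Conditions: Bu4NF, AcOH (1:1), THF, 40 °C
Reagents that add atoms: none
Why: Fluoride desilylation of the only silyl ether, buffered with acetic acid so that no free alkoxide triggers a premature oxy-Cope shift.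

Step 16
Reactants: 20 tetraol
Product: 21 α-ketol (C7 ketone; 10β-OH, 1β-OH, 6β-OH; 1α-vinyl; 6α-(Z)-alkenyl; 8β-OPMB)
Conditions: SO3·pyridine, DMSO, i-Pr2NEt, CH2Cl2, 0 °C
Reagents that add atoms: none
Why: Parikh–Doering oxidation of the only secondary alcohol (C7); the three tertiary hydroxyls and the C8 ether are inert.

Step 17
Reactants: 22 benzyl 2-(diethoxyphosphoryl)acetate
Product: 23 benzyl 2-(diethoxyphosphoryl)-3-(triisopropylsilyloxy)propanoate (racemic)
Conditions: NaH, THF, 0 °C; then i-Pr3SiOCH2Cl, 0 °C to rt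
Reagents that add atoms: (triisopropylsiloxy)methyl chloride, ClCO[Si](C(C)C)(C(C)C)C(C)C
Why: C-Alkylation of a phosphonoacetate anion with a chloromethyl ether installs the protected C13 oxygen.

Step 18
Reactants: 23 benzyl ester
Product: 24 2-(diethoxyphosphoryl)-3-(triisopropylsilyloxy)propanoic acid
Conditions: H2 (1 atm), Pd/C, EtOAc, rt
Reagents that add atoms: none
Why: Hydrogenolysis of the benzyl ester under neutral conditions avoids base-induced β-elimination of the silyloxy group.

Step 19
Reactants: 24 acid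
Product: 25 2-(diethoxyphosphoryl)-3-(triisopropylsilyloxy)propanoyl chloride (used crude)
Conditions: (COCl)2, DMF (cat.), CH2Cl2, 0 °C
Reagents that add atoms: oxalyl chloride, ClC(=O)C(Cl)=O
Why: Acid chloride formation through the Vilsmeier-type chloroiminium intermediate.

Step 20
Reactants: 21 α-ketol; 25 acid chloride
Product: 28 macrocyclic butenolide (ten-membered ring with C1 ketone, 10-OH, 4-OPMB, 8-OPMB, 13-OTIPS and the 5E ylidene butenolide), via potassium enolate 26 (not isolated), via enol phosphonoacetate 27 (not isolated)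
Conditions: KN(SiMe3)2 (1.05 equiv), 18-crown-6, THF, −78 to −20 °C; 25, −78 °C; then LiCl, DBU, MeCN, 0 °C to rt
Reagents that add atoms: none
Why: Deprotonation of the most acidic hydroxyl (the α-ketol O–H at C6) triggers a [3,3] sigmatropic (anionic oxy-Cope) shift of the 1,5-diene C3=C2–C1–C6–C5=C4 in which C1–C6 breaks and C3–C4 forms; after enol–keto proton shuffling the single negative charge rests on the C6 enolate of the 1,2-dicarbonyl, which is O-acylated by 25 and then undergoes intramolecular Horner–Wadsworth–Emmons olefination of the C7 ketone. The closest known reaction types are the anionic oxy-Cope ring expansion of 1,2-dialkenylcyclohexanols to cyclodec-5-enones and butenolide formation by intramolecular HWE reaction of α-(phosphonoacetoxy) ketones. The ten-membered carbocycle is closed by the sigmatropic ring expansion (six to ten) and the butenolide by 5-exo-trig attack of the phosphonate carbanion on C7. C4 is set by chirality transfer from C1/C6 through the chair transition state in which the C6, C8 and C10 oxygens and the C1 vinyl group are axial and the (Z)-enol ether sits equatorial on C6, and the same chair gives C5=C6 with C7 cis to C4 (5E). The step needs this chair rather than the ring-flipped one (which would give the C4 epimer and the other alkene isomer) and it needs the charge to end on O6: the first is secured because the flipped chair places C10–CH3 and the C6 alkenyl group syn-diaxial, the second because the C7 ketone makes the C6 enolate by far the weakest base in the molecule.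

Step 21
Reactants: 28 macrocyclic butenolide
Product: 29 C13 alcohol
Conditions: HF·pyridine, pyridine/THF, 0 °C to rt
Reagents that add atoms: none
Why: Fluoride-mediated cleavage of the only silyl ether (primary TIPS); the PMB ethers, ketone and enol lactone are untouched.

Step 22
Reactants: 29 C13 alcohol
Product: 30 10,13-diacetate
Conditions: Ac2O, DMAP, Et3N, CH2Cl2, rt to 40 °C
Reagents that add atoms: acetic anhydride, CC(=O)OC(C)=O
Why: DMAP-catalysed acyl transfer acetylates the primary C13–OH and the tertiary C10 α-ketol hydroxyl, which are the only free hydroxyls because C4 and C8 are PMB ethers and C1 is still a ketone.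

Step 23
Reactants: 30 10,13-diacetate
Product: 32 target hemiketal (CNP0203479.1), via keto diol 31 (not isolated)
Conditions: DDQ, CH2Cl2/pH 7 buffer, 0 °C to rt
Reagents that add atoms: none
Why: Oxidative PMB cleavage frees C8–OH and C4–OH, and the C4 hydroxyl adds transannularly to the C1 ketone (5-exo hemiketalisation) to give the cis-bridged tetrahydrofuran, the C1 configuration being dictated by the bridge under thermodynamic control.

**Compound list**

1 | (−)-quinic acid | OC(=O)[C@]1(O)C[C@@H](O)[C@@H](O)[C@H](O)C1 | starting material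
2 | quinide (quinic acid 1,5-lactone) | O=C1O[C@@H]2C[C@@]1(O)C[C@@H](O)[C@H]2O | intermediate
3 | 3-O-(4-methoxybenzyl)quinide | O=C1O[C@@H]2C[C@@]1(O)C[C@@H](OCc3ccc(OC)cc3)[C@H]2O | intermediate
4 | 3-O-(4-methoxybenzyl)-4-O-(triisopropylsilyl)quinide | O=C1O[C@@H]2C[C@@]1(O)C[C@@H](OCc3ccc(OC)cc3)[C@H]2O[Si](C(C)C)(C(C)C)C(C)C | intermediate
5 | 1-(hydroxymethyl)-3-(PMB-oxy)-4-(TIPS-oxy)cyclohexane-1,5-diol | OC[C@]1(O)C[C@@H](OCc2ccc(OC)cc2)[C@@H](O[Si](C(C)C)(C(C)C)C(C)C)[C@H](O)C1 | intermediate
6 | 5-hydroxy-3-(PMB-oxy)-4-(TIPS-oxy)cyclohexan-1-one | O=C1C[C@@H](OCc2ccc(OC)cc2)[C@@H](O[Si](C(C)C)(C(C)C)C(C)C)[C@H](O)C1 | intermediate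
7 | 5-O-mesylate of 6 | O=C1C[C@@H](OCc2ccc(OC)cc2)[C@@H](O[Si](C(C)C)(C(C)C)C(C)C)[C@H](OS(C)(=O)=O)C1 | intermediate
8 | (4S,5R)-5-(PMB-oxy)-4-(TIPS-oxy)cyclohex-2-en-1-one | O=C1C[C@@H](OCc2ccc(OC)cc2)[C@@H](O[Si](C(C)C)(C(C)C)C(C)C)C=C1 | intermediate
9 | tertiary allylic alcohol (10β-OH, 10α-CH3, 7β-OTIPS, 8β-OPMB) | C[C@]1(O)C[C@@H](OCc2ccc(OC)cc2)[C@@H](O[Si](C(C)C)(C(C)C)C(C)C)C=C1 | intermediate
10 | triol (1α,6α-diol of 9) | C[C@]1(O)C[C@@H](OCc2ccc(OC)cc2)[C@@H](O[Si](C(C)C)(C(C)C)C(C)C)[C@H](O)[C@@H]1O | intermediate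
11 | acyloin (C6 ketone, 1α-OH) | C[C@]1(O)C[C@@H](OCc2ccc(OC)cc2)[C@@H](O[Si](C(C)C)(C(C)C)C(C)C)C(=O)[C@@H]1O | intermediate
12 | 1-(trimethylsilyl)prop-1-yne | CC#C[Si](C)(C)C | starting material
13 | 1-bromoprop-1-yne | CC#CBr | intermediate
14 | 4-methoxybenzyl alcohol | COc1ccc(CO)cc1 | starting material
15 | (Z)-1-bromo-2-[(4-methoxybenzyl)oxy]prop-1-ene | Br/C=C(/C)OCc1ccc(OC)cc1 | intermediate
16 | (Z)-2-[(4-methoxybenzyl)oxy]prop-1-enyllithium | [Li]/C=C(/C)OCc1ccc(OC)cc1 | intermediate
17 | C6 adduct (6β-OH, 6α-(Z)-alkenyl, 1α-OH) | C[C@]1(O)C[C@@H](OCc2ccc(OC)cc2)[C@@H](O[Si](C(C)C)(C(C)C)C(C)C)[C@](O)(/C=C(/C)OCc2ccc(OC)cc2)[C@@H]1O | intermediate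
18 | C1 ketone | C[C@]1(O)C[C@@H](OCc2ccc(OC)cc2)[C@@H](O[Si](C(C)C)(C(C)C)C(C)C)[C@](O)(/C=C(/C)OCc2ccc(OC)cc2)C1=O | intermediate
19 | divinyl diol (1β-OH, 1α-vinyl) | C[C@]1(O)C[C@@H](OCc2ccc(OC)cc2)[C@@H](O[Si](C(C)C)(C(C)C)C(C)C)[C@](O)(/C=C(/C)OCc2ccc(OC)cc2)[C@]1(O)C=C | intermediate
20 | tetraol (7β-OH free) | C[C@]1(O)C[C@@H](OCc2ccc(OC)cc2)[C@@H](O)[C@](O)(/C=C(/C)OCc2ccc(OC)cc2)[C@]1(O)C=C | intermediate
21 | α-ketol, substrate of the key step (C7 ketone) | C[C@]1(O)C[C@@H](OCc2ccc(OC)cc2)C(=O)[C@](O)(/C=C(/C)OCc2ccc(OC)cc2)[C@]1(O)C=C | intermediate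
22 | benzyl 2-(diethoxyphosphoryl)acetate | CCOP(=O)(CC(=O)OCc1ccccc1)OCC | starting material
23 | benzyl 2-(diethoxyphosphoryl)-3-(triisopropylsilyloxy)propanoate (racemic) | CCOP(=O)(OCC)C(CO[Si](C(C)C)(C(C)C)C(C)C)C(=O)OCc1ccccc1 | intermediate
24 | 2-(diethoxyphosphoryl)-3-(triisopropylsilyloxy)propanoic acid (racemic) | CCOP(=O)(OCC)C(CO[Si](C(C)C)(C(C)C)C(C)C)C(=O)O | intermediate
25 | 2-(diethoxyphosphoryl)-3-(triisopropylsilyloxy)propanoyl chloride (racemic) | CCOP(=O)(OCC)C(CO[Si](C(C)C)(C(C)C)C(C)C)C(Cl)=O | intermediate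
26 | potassium C6 enolate of the ring-expanded 1,6,7-trione | O=C1/C(=C\[C@](C)(OCc2ccc(OC)cc2)CCC(=O)[C@@](C)(O)C[C@H]1OCc1ccc(OC)cc1)[O-].[K+] | intermediate
27 | C6 enol phosphonoacetate | O=C1/C(=C\[C@](C)(OCc2ccc(OC)cc2)CCC(=O)[C@@](C)(O)C[C@H]1OCc1ccc(OC)cc1)OC(=O)C(CO[Si](C(C)C)(C(C)C)C(C)C)P(=O)(OCC)OCC | intermediate
28 | macrocyclic butenolide (13-OTIPS, 4-OPMB, 8-OPMB, 10-OH, C1 ketone) | CC(C)[Si](C(C)C)(C(C)C)OCC1=C2/C(=C\[C@](C)(OCc3ccc(OC)cc3)CCC(=O)[C@@](C)(O)C[C@H]2OCc2ccc(OC)cc2)OC1=O | intermediate
29 | C13 alcohol | OCC1=C2/C(=C\[C@](C)(OCc3ccc(OC)cc3)CCC(=O)[C@@](C)(O)C[C@H]2OCc2ccc(OC)cc2)OC1=O | intermediate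
30 | 10,13-diacetate | CC(=O)OCC1=C2/C(=C\[C@](C)(OCc3ccc(OC)cc3)CCC(=O)[C@@](C)(OC(C)=O)C[C@H]2OCc2ccc(OC)cc2)OC1=O | intermediate
31 | keto diol (open form of the target) | CC(=O)OCC1=C2/C(=C\[C@](C)(O)CCC(=O)[C@@](C)(OC(C)=O)C[C@H]2O)OC1=O | intermediate
32 | CNP0203479.1 | CC(=O)OCC1=C2/C(=C\[C@@]3(C)CC[C@](O)(O3)[C@@](C)(OC(C)=O)C[C@H]2O)OC1=O | target

**Step count and risks**

Total step count: 23. Longest linear sequence: 18 steps from (−)-quinic acid (steps 1–9, 12–16, 20–23).

Steps most likely to fail:

Step 20. Three processes may go wrong. An anionic α-ketol shift or C8 epimerisation may outrun the sigmatropic shift; reaction through the ring-flipped chair would lose control of C4 and of the alkene geometry; and β-elimination of silanolate from the phosphonate anion may precede olefination. The fallback is neutral and stepwise; it sets out from 21 and comes back at 29. The three hydroxyls of 21 are silylated (TMSOTf, 2,6-lutidine) to the tris(trimethylsilyl) ether F1. Heating F1 (toluene, 110–140 °C) in a thermal siloxy-Cope rearrangement should give the ring-expanded bis(silyl enol ether) F2. One equivalent of MeLi at −78 °C should cleave the more electrophilic 2-siloxy-enone silyl ether to the lithium C6 enolate, which is acylated with 25 to the silylated enol phosphonoacetate F3. LiCl/DBU then closes the silylated butenolide F4, and HF·pyridine removes all silyl groups (C1 enol ether to ketone, O10, O13) to give 29.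

Step 14. Addition may occur from the β face through a chelated, ring-flipped conformer, or the doubly neopentyl ketone may fail to react. The fallback sets out from 18 and comes back at 19. Addition of the small sp nucleophile HC≡CMgBr, which follows the axial trajectory more strictly and is less sensitive to the flanking substituents, should give the ethynyl carbinol F5. Semihydrogenation over Pd/CaCO3–Pb(OAc)2 (Lindlar catalyst) with quinoline then gives 19.

Step 11. The alkoxide may attack bromine (halophilic attack), add and eliminate to the ynol ether, or isomerise the alkyne to the bromoallene, and the E/Z ratio may be poor. The fallback sets out from 14 and comes back at 15. Hg(OAc)2-catalysed transetherification of 14 with 2-methoxypropene should give 4-methoxybenzyl isopropenyl ether F6. Bromine addition at −78 °C gives the 1,2-dibromide F7, and dehydrobromination with DBU gives the β-bromo enol ether, from which the Z isomer 15 is separated.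

Further compounds
F1 | step 20 | tris(trimethylsilyl) ether of 21 | C[C@]1(O[Si](C)(C)C)C[C@@H](OCc2ccc(OC)cc2)C(=O)[C@](O[Si](C)(C)C)(/C=C(/C)OCc2ccc(OC)cc2)[C@]1(O[Si](C)(C)C)C=C
F2 | step 20 | ring-expanded bis(silyl enol ether) (C1 and C6 OTMS enol ethers, 10-OTMS, C7 ketone) | O=C1/C(=C\[C@](C)(OCc2ccc(OC)cc2)C/C=C(\O[Si](C)(C)C)[C@@](C)(O[Si](C)(C)C)C[C@H]1OCc1ccc(OC)cc1)O[Si](C)(C)C
F3 | step 20 | silylated enol phosphonoacetate (C1 OTMS enol ether, 10-OTMS) | O=C1/C(=C\[C@](C)(OCc2ccc(OC)cc2)C/C=C(\O[Si](C)(C)C)[C@@](C)(O[Si](C)(C)C)C[C@H]1OCc1ccc(OC)cc1)OC(=O)C(CO[Si](C(C)C)(C(C)C)C(C)C)P(=O)(OCC)OCC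
F4 | step 20 | silylated butenolide (C1 OTMS enol ether, 10-OTMS, 13-OTIPS) | CC(C)[Si](C(C)C)(C(C)C)OCC1=C2/C(=C\[C@](C)(OCc3ccc(OC)cc3)C/C=C(\O[Si](C)(C)C)[C@@](C)(O[Si](C)(C)C)C[C@H]2OCc2ccc(OC)cc2)OC1=O
F5 | step 14 | ethynyl carbinol (1β-OH, 1α-ethynyl analogue of 19) | C[C@]1(O)C[C@@H](OCc2ccc(OC)cc2)[C@@H](O[Si](C(C)C)(C(C)C)C(C)C)[C@](O)(/C=C(/C)OCc2ccc(OC)cc2)[C@]1(O)C#C
F6 | step 11 | 4-methoxybenzyl isopropenyl ether | C=C(C)OCc1ccc(OC)cc1
F7 | step 11 | 1,2-dibromo-2-[(4-methoxybenzyl)oxy]propane | CC(Br)(CBr)OCc1ccc(OC)cc1
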